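**Strategy.** The isochromanone is disconnected at the C8a–C1 bond. C1 is carried as the acetal carbon of a MOM ether on the C3 oxygen. Acid converts it into an oxocarbenium ion, which is captured by C8a, the free benzo-ring position that lies ortho to the C8 oxygen and para to the C6 oxygen and is therefore the most electron-rich, closing ring B (the pyran ring) in one operation. C1 oxidation and debenzylation then finish the synthesis. The precursor is an open-chain (1R,2S) 3-aryl-2-(methoxymethoxy)propanoate carrying the E-fumarate at the benzylic carbon. It is built MOM-first, by an amine-catalysed Michael addition of (methoxymethoxy)acetaldehyde to an arylidene malonate, so that the C3 hydroxyl is never free beside an ester.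

Key step: step 12

Assumption: allyl methyl malonate (7) and benzyl glyoxylate (16) are taken as purchasable; (methoxymethoxy)acetaldehyde is not and is made in steps 6 and 7.

Step 1
Reactants: 1 5-bromo-2-hydroxy-3-methoxybenzaldehyde
Product: 2 5-bromo-2,3-dihydroxybenzaldehyde
Conditions: BBr3, CH2Cl2, −78 °C to rt; H2O
Reagents that add atoms: none
Why: Boron tribromide cleavage of the aryl methyl ether (complexation at oxygen, then bromide attack on the methyl group); the phenol and the aldehyde are recovered on hydrolysis.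

Step 2
Reactants: 2 5-bromo-2,3-dihydroxybenzaldehyde
Product: 3 2,3-bis(benzyloxy)-5-bromobenzaldehyde
Conditions: BnBr, K2CO3, DMF, 60 °C
Reagents that add atoms: benzyl bromide, BrCc1ccccc1
Why: Williamson etherification of both phenols with a reactive benzylic halide under carbonate conditions that leave the aldehyde alone.

Step 3
Reactants: 3 2,3-bis(benzyloxy)-5-bromobenzaldehyde
Product: 5 2,3-bis(benzyloxy)-5-hydroxybenzaldehyde, via arylboronic pinacol ester 4 (not isolated)
Conditions: B2pin2, PdCl2(dppf) (3 mol %), KOAc, 1,4-dioxane, 90 °C; then 30% aq. H2O2, aq. NaOH, THF, 0 °C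
Reagents that add atoms: hydrogen peroxide, OO (phenol oxygen of 5); bis(pinacolato)diboron, CC1(C)OB(OC1(C)C)B1OC(C)(C)C(C)(C)O1 (boryl group of 4 only)
Why: Miyaura borylation (oxidative addition of zerovalent palladium into the C–Br bond, acetate-assisted transmetallation, reductive elimination), then peroxide oxidation of the C–B bond with 1,2-aryl shift, which at 0 °C should be much faster than attack on the non-phenolic aldehyde.

Step 4
Reactants: 5 2,3-bis(benzyloxy)-5-hydroxybenzaldehyde
Product: 6 2,3,5-tris(benzyloxy)benzaldehyde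
Conditions: BnBr, K2CO3, DMF, rt
Reagents that add atoms: benzyl bromide, BrCc1ccccc1
Why: Williamson etherification of the remaining phenol.

Step 5
Reactants: 6 2,3,5-tris(benzyloxy)benzaldehyde; 7 allyl methyl malonate
Product: 8 allyl methyl 2-[2,3,5-tris(benzyloxy)benzylidene]malonate (E/Z mixture)
Conditions: piperidine (10 mol %), AcOH (10 mol %), toluene, reflux, Dean–Stark
Reagents that add atoms: none
Why: Knoevenagel condensation of a non-enolisable aryl aldehyde with a malonate, driven by azeotropic removal of water; the E/Z ratio is irrelevant because the malonate carbon later becomes sp2.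

Step 6
Reactants: 9 (Z)-but-2-ene-1,4-diol
Product: 10 (Z)-1,4-bis(methoxymethoxy)but-2-ene
Conditions: MOMCl, i-Pr2NEt, CH2Cl2, 0 °C to rt
Reagents that add atoms: chloromethyl methyl ether, COCCl
Why: O-alkylation of both primary alcohols by the α-chloro ether with a hindered amine base (MOM ether formation).

Step 7
Reactants: 10 (Z)-1,4-bis(methoxymethoxy)but-2-ene
Product: 11 2-(methoxymethoxy)acetaldehyde
Conditions: O3, CH2Cl2, −78 °C; then Me2S, −78 °C to rt (used as a solution)
Reagents that add atoms: ozone, [O-][O+]=O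
Why: Ozonolysis with reductive work-up cleaves the symmetrical alkene into two molecules of the α-alkoxy aldehyde; the acetals are inert to ozone.

Step 8
Reactants: 8 allyl methyl 2-[2,3,5-tris(benzyloxy)benzylidene]malonate; 11 2-(methoxymethoxy)acetaldehyde
Product: 12 allyl methyl 2-[(1S,2S)-2-(methoxymethoxy)-3-oxo-1-(2,3,5-tris(benzyloxy)phenyl)propyl]malonate
Conditions: (R)-α,α-diphenylprolinol trimethylsilyl ether (20 mol %), PhCO2H (20 mol %), 11 (3 equiv), CHCl3, 4 °C to rt
Reagents that add atoms: none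
Why: Enamine-catalysed asymmetric Michael addition of an aldehyde to an arylidene malonate: the diphenyl(silyloxy)methyl group shields one face of the (E)-enamine of 11 and an acyclic synclinal transition state should give the syn adduct, so the (R)-catalyst (mirror-image sense of the well-studied (S)-series) should set both C3 and C4 as drawn, with the malonate carbon formed as an inconsequential epimer mixture.

Step 9
Reactants: 12 allyl methyl 2-[(1S,2S)-2-(methoxymethoxy)-3-oxo-1-(2,3,5-tris(benzyloxy)phenyl)propyl]malonate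
Product: 14 allyl methyl 2-[(1S,2S)-3-methoxy-2-(methoxymethoxy)-3-oxo-1-(2,3,5-tris(benzyloxy)phenyl)propyl]malonate, via carboxylic acid 13 (not isolated)
Conditions: NaClO2, NaH2PO4, 2-methyl-2-butene (large excess), t-BuOH/H2O, 0 °C; then TMSCHN2, toluene/MeOH, 0 °C
Reagents that add atoms: sodium chlorite, [Na+].[O-]Cl=O; (trimethylsilyl)diazomethane, C[Si](C)(C)C=[N+]=[N-]
Why: Pinnick oxidation of the aldehyde with an alkene scavenger that protects the electron-rich ring and the allyl group from hypochlorous acid, then O-methylation by diazomethane generated in situ; neither operation is basic, so the α-alkoxy centre C3 should not epimerise.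

Step 10
Reactants: 14 allyl methyl 2-[(1S,2S)-3-methoxy-2-(methoxymethoxy)-3-oxo-1-(2,3,5-tris(benzyloxy)phenyl)propyl]malonate
Product: 15 3-methoxy-2-[(1S,2S)-3-methoxy-2-(methoxymethoxy)-3-oxo-1-(2,3,5-tris(benzyloxy)phenyl)propyl]-3-oxopropanoic acid
Conditions: Pd(PPh3)4 (5 mol %), morpholine, THF, rt; aq. KHSO4
Reagents that add atoms: none
Why: Tsuji–Trost deallylation: zerovalent palladium ionises the allyl ester to a π-allyl complex that morpholine intercepts, leaving methyl esters, MOM and benzyl ethers untouched, and at room temperature the malonic half-acid should not decarboxylate.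

Step 11
Reactants: 15 3-methoxy-2-[(1S,2S)-3-methoxy-2-(methoxymethoxy)-3-oxo-1-(2,3,5-tris(benzyloxy)phenyl)propyl]-3-oxopropanoic acid; 16 benzyl glyoxylate
Product: 17 4-benzyl 1-methyl (E)-2-[(1R,2S)-3-methoxy-2-(methoxymethoxy)-3-oxo-1-(2,3,5-tris(benzyloxy)phenyl)propyl]but-2-enedioate
Conditions: piperidine (20 mol %), pyridine, 40 °C
Reagents that add atoms: none
Why: Doebner-type decarboxylative Knoevenagel condensation of a malonic half-ester with the highly electrophilic glyoxylate; antiperiplanar loss of CO2 and hydroxide from the aldol adduct, together with the thermodynamic preference of 2-alkylfumarates, should give the E alkene (ester groups trans), while the epimeric malonate centre disappears and C3 and C4 are untouched.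

Step 12
Reactants: 17 4-benzyl 1-methyl (E)-2-[(1R,2S)-3-methoxy-2-(methoxymethoxy)-3-oxo-1-(2,3,5-tris(benzyloxy)phenyl)propyl]but-2-enedioate
Product: 18 4-benzyl 1-methyl (E)-2-[(3S,4R)-5,6,8-tris(benzyloxy)-3-(methoxycarbonyl)isochroman-4-yl]but-2-enedioate
Conditions: TMSOTf (0.3 equiv), CH2Cl2, −40 to 0 °C; Et3N quench
Reagents that add atoms: none
Why: The silyl triflate (and the triflic acid it liberates) binds the more basic methoxy oxygen of the O–CH2–OMe group and expels it, leaving the oxocarbenium ion C3–O+=CH2, made more electrophilic by the neighbouring ester. The arene carbon that becomes C8a attacks this cation and the Wheland intermediate loses a proton, so the C8a–C1 bond and ring B form together and the acid is regenerated. This is an oxa-Pictet–Spengler reaction, that is an intramolecular Friedel–Crafts alkylation by an α-alkoxy carbocation, established for MOM ethers of 2-arylethanols. The closure is 6-endo-trig, since both atoms of the O+=CH2 unit end up inside the new six-membered ring. No stereocentre is created; C3 and C4 were set in step 8 and are only carried through. The step needs site selectivity on the arene and tolerance of the benzyl groups: the tether reaches only C8a, which is also para to the C6 ether oxygen and ortho to the C8 ether oxygen, and substoichiometric promoter at low temperature should leave the benzyl ethers, the benzyl ester and the fumarate untouched.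

Step 13
Reactants: 18 4-benzyl 1-methyl (E)-2-[(3S,4R)-5,6,8-tris(benzyloxy)-3-(methoxycarbonyl)isochroman-4-yl]but-2-enedioate
Product: 20 4-benzyl 1-methyl (E)-2-[(3S,4R)-5,6,8-tris(benzyloxy)-3-(methoxycarbonyl)-1-oxoisochroman-4-yl]but-2-enedioate, via lactol 19 (not isolated)
Conditions: DDQ, CH2Cl2/pH 7 buffer, 0 °C to rt; then PhI(OAc)2, TEMPO (20 mol %), rt
Reagents that add atoms: water, O
Why: DDQ abstracts hydride from C1–H (benzylic, α to the ring oxygen, conjugated with the C6 and C8 ether oxygens), water traps the cation as the lactol, and the oxoammonium species from TEMPO and PhI(OAc)2 oxidises the lactol to the lactone; C4–H, next to the electron-poor alkene, is much less hydridic.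

Step 14
Reactants: 20 4-benzyl 1-methyl (E)-2-[(3S,4R)-5,6,8-tris(benzyloxy)-3-(methoxycarbonyl)-1-oxoisochroman-4-yl]but-2-enedioate
Product: 21 (E)-4-methoxy-4-oxo-3-[(3S,4R)-5,6,8-trihydroxy-3-(methoxycarbonyl)-1-oxoisochroman-4-yl]but-2-enoic acid (CNP0546035.1)
Conditions: BCl3, C6HMe5, CH2Cl2, −78 to −20 °C; MeOH/H2O quench, degassed work-up
Reagents that add atoms: none
Why: Lewis acid debenzylation: boron trichloride cleaves the three aryl benzyl ethers and the benzyl ester while pentamethylbenzene scavenges the benzyl cations, and the methyl esters, the lactone and the alkene (which hydrogenolysis would reduce) should survive.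

**Compound list** (12–15 are epimer mixtures at the malonate carbon)

1 | 5-bromo-2-hydroxy-3-methoxybenzaldehyde | COc1cc(Br)cc(C=O)c1O | starting material
2 | 5-bromo-2,3-dihydroxybenzaldehyde | O=Cc1cc(Br)cc(O)c1O | intermediate
3 | 2,3-bis(benzyloxy)-5-bromobenzaldehyde | O=Cc1cc(Br)cc(OCc2ccccc2)c1OCc1ccccc1 | intermediate
4 | 2,3-bis(benzyloxy)-5-(4,4,5,5-tetramethyl-1,3,2-dioxaborolan-2-yl)benzaldehyde | O=Cc1cc(B2OC(C)(C)C(C)(C)O2)cc(OCc2ccccc2)c1OCc1ccccc1 | intermediate
5 | 2,3-bis(benzyloxy)-5-hydroxybenzaldehyde | O=Cc1cc(O)cc(OCc2ccccc2)c1OCc1ccccc1 | intermediate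
6 | 2,3,5-tris(benzyloxy)benzaldehyde | O=Cc1cc(OCc2ccccc2)cc(OCc2ccccc2)c1OCc1ccccc1 | intermediate
7 | allyl methyl malonate | COC(=O)CC(=O)OCC=C | starting material
8 | allyl methyl 2-[2,3,5-tris(benzyloxy)benzylidene]malonate (E/Z mixture) | COC(=O)C(=Cc1cc(OCc2ccccc2)cc(OCc2ccccc2)c1OCc1ccccc1)C(=O)OCC=C | intermediate
9 | (Z)-but-2-ene-1,4-diol | OC/C=C\CO | starting material
10 | (Z)-1,4-bis(methoxymethoxy)but-2-ene | COCOC/C=C\COCOC | intermediate
11 | 2-(methoxymethoxy)acetaldehyde | COCOCC=O | intermediate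
12 | allyl methyl 2-[(1S,2S)-2-(methoxymethoxy)-3-oxo-1-(2,3,5-tris(benzyloxy)phenyl)propyl]malonate | COC(=O)C(C(=O)OCC=C)[C@@H](c1c(OCc2ccccc2)c(OCc2ccccc2)cc(OCc2ccccc2)c1)[C@H](OCOC)C=O | intermediate
13 | (2S,3S)-4-[(allyloxy)carbonyl]-5-methoxy-2-(methoxymethoxy)-5-oxo-3-[2,3,5-tris(benzyloxy)phenyl]pentanoic acid | COC(=O)C(C(=O)OCC=C)[C@@H](c1c(OCc2ccccc2)c(OCc2ccccc2)cc(OCc2ccccc2)c1)[C@H](OCOC)C(=O)O | intermediate
14 | allyl methyl 2-[(1S,2S)-3-methoxy-2-(methoxymethoxy)-3-oxo-1-(2,3,5-tris(benzyloxy)phenyl)propyl]malonate | COC(=O)C(C(=O)OCC=C)[C@@H](c1c(OCc2ccccc2)c(OCc2ccccc2)cc(OCc2ccccc2)c1)[C@H](OCOC)C(=O)OC | intermediate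
15 | 3-methoxy-2-[(1S,2S)-3-methoxy-2-(methoxymethoxy)-3-oxo-1-(2,3,5-tris(benzyloxy)phenyl)propyl]-3-oxopropanoic acid | COC(=O)C(C(=O)O)[C@@H](c1c(OCc2ccccc2)c(OCc2ccccc2)cc(OCc2ccccc2)c1)[C@H](OCOC)C(=O)OC | intermediate
16 | benzyl glyoxylate | O=CC(=O)OCc1ccccc1 | starting material
17 | 4-benzyl 1-methyl (E)-2-[(1R,2S)-3-methoxy-2-(methoxymethoxy)-3-oxo-1-(2,3,5-tris(benzyloxy)phenyl)propyl]but-2-enedioate | COC(=O)/C(=C/C(=O)OCc1ccccc1)[C@@H](c1c(OCc2ccccc2)c(OCc2ccccc2)cc(OCc2ccccc2)c1)[C@H](OCOC)C(=O)OC | intermediate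
18 | 4-benzyl 1-methyl (E)-2-[(3S,4R)-5,6,8-tris(benzyloxy)-3-(methoxycarbonyl)isochroman-4-yl]but-2-enedioate | COC(=O)/C(=C/C(=O)OCc1ccccc1)[C@H]1c2c(OCc3ccccc3)c(OCc3ccccc3)cc(OCc3ccccc3)c2CO[C@@H]1C(=O)OC | intermediate
19 | 4-benzyl 1-methyl (E)-2-[(3S,4R)-5,6,8-tris(benzyloxy)-1-hydroxy-3-(methoxycarbonyl)isochroman-4-yl]but-2-enedioate (C1 epimers) | COC(=O)/C(=C/C(=O)OCc1ccccc1)[C@H]1c2c(OCc3ccccc3)c(OCc3ccccc3)cc(OCc3ccccc3)c2C(O)O[C@@H]1C(=O)OC | intermediate
20 | 4-benzyl 1-methyl (E)-2-[(3S,4R)-5,6,8-tris(benzyloxy)-3-(methoxycarbonyl)-1-oxoisochroman-4-yl]but-2-enedioate | COC(=O)/C(=C/C(=O)OCc1ccccc1)[C@H]1c2c(OCc3ccccc3)c(OCc3ccccc3)cc(OCc3ccccc3)c2C(=O)O[C@@H]1C(=O)OC | intermediate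
21 | (E)-4-methoxy-4-oxo-3-[(3S,4R)-5,6,8-trihydroxy-3-(methoxycarbonyl)-1-oxoisochroman-4-yl]but-2-enoic acid | COC(=O)/C(=C/C(=O)O)[C@H]1c2c(O)c(O)cc(O)c2C(=O)O[C@@H]1C(=O)OC | target

**Total step count:** 14. **Longest linear sequence:** 12 steps (steps 1–5 and 8–14; steps 6–7 are the side branch to 11).

**Steps most likely to fail**

Step 8. The enamine may add too slowly to the electron-rich, ortho-substituted arylidene malonate, so that retro-Knoevenagel cleavage or erosion of the syn selectivity competes. The fallback replaces catalytic enamine activation by a stoichiometric chiral azaenolate and sets out from 11 and 8. Aldehyde 11 is condensed with 1-amino-2-(methoxymethyl)pyrrolidine (one enantiomer, whichever gives the 1S,2S adduct) to the hydrazone (E)-N-[2-(methoxymethoxy)ethylidene]-2-(methoxymethyl)pyrrolidin-1-amine F1. Deprotonation with LiN(i-Pr)2 at −78 °C and addition of the lithium azaenolate to 8 should give the hydrazone adduct allyl methyl 2-[(1S,2S,3E)-2-(methoxymethoxy)-3-{[2-(methoxymethyl)pyrrolidin-1-yl]imino}-1-(2,3,5-tris(benzyloxy)phenyl)propyl]malonate F2. Two-phase hydrolysis with aqueous oxalic acid releases the auxiliary and returns to the route at 12.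

Step 11. Condensation at the congested malonate carbon may be slow, so that simple protodecarboxylation of the half-acid or base-induced epimerisation at the benzylic carbon competes. The fallback makes the C–C bond by alkylation and the alkene by selenoxide elimination, and sets out from 14. NaH and benzyl bromoacetate in DMF should give the quaternary triester 1-allyl 2-benzyl 1-methyl 1-[(1R,2S)-3-methoxy-2-(methoxymethoxy)-3-oxo-1-(2,3,5-tris(benzyloxy)phenyl)propyl]ethane-1,1,2-tricarboxylate F3. Pd(PPh3)4 and morpholine remove the allyl group to give 4-(benzyloxy)-2-(methoxycarbonyl)-2-[(1R,2S)-3-methoxy-2-(methoxymethoxy)-3-oxo-1-(2,3,5-tris(benzyloxy)phenyl)propyl]-4-oxobutanoic acid F4. F4 loses CO2 in warm toluene to the succinate 4-benzyl 1-methyl 2-[(1S,2S)-3-methoxy-2-(methoxymethoxy)-3-oxo-1-(2,3,5-tris(benzyloxy)phenyl)propyl]butanedioate F5. Kinetic enolisation at the CH2 group with LiN(SiMe3)2 at −78 °C and PhSeCl give the selenide 4-benzyl 1-methyl 2-[(1S,2S)-3-methoxy-2-(methoxymethoxy)-3-oxo-1-(2,3,5-tris(benzyloxy)phenyl)propyl]-3-(phenylselanyl)butanedioate F6. Oxidation with H2O2 and syn elimination of the selenoxide, which can only occur across the two former succinate carbons, returns to the route at 17.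

Step 12. The acetal may ionise in the unproductive sense with loss of the C1 carbon, or acid may cleave or migrate benzyl groups on the very electron-rich ring. The fallback introduces C1 intermolecularly at the aldehyde oxidation level and sets out from 17. Vilsmeier–Haack formylation (POCl3, DMF) at the same arene carbon should give 4-benzyl 1-methyl (E)-2-[(1R,2S)-3-methoxy-2-(methoxymethoxy)-3-oxo-1-(3,5,6-tris(benzyloxy)-2-formylphenyl)propyl]but-2-enedioate F7. Removal of the MOM group (TMSBr, CH2Cl2, −30 °C) frees the C3 hydroxyl, which closes onto the neighbouring formyl group, and the route is rejoined at lactol 19 for the TEMPO/PhI(OAc)2 oxidation of step 13.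

Further compounds (the SMILES of F1 and F2 omit the configuration of the auxiliary)
F1 | step 8 | (E)-N-[2-(methoxymethoxy)ethylidene]-2-(methoxymethyl)pyrrolidin-1-amine | COCOC/C=N/N1CCCC1COC
F2 | step 8 | allyl methyl 2-[(1S,2S,3E)-2-(methoxymethoxy)-3-{[2-(methoxymethyl)pyrrolidin-1-yl]imino}-1-(2,3,5-tris(benzyloxy)phenyl)propyl]malonate | COC(=O)C(C(=O)OCC=C)[C@@H](c1c(OCc2ccccc2)c(OCc2ccccc2)cc(OCc2ccccc2)c1)[C@H](OCOC)/C=N/N1CCCC1COC
F3 | step 11 | 1-allyl 2-benzyl 1-methyl 1-[(1R,2S)-3-methoxy-2-(methoxymethoxy)-3-oxo-1-(2,3,5-tris(benzyloxy)phenyl)propyl]ethane-1,1,2-tricarboxylate | COC(=O)C(CC(=O)OCc1ccccc1)(C(=O)OCC=C)[C@@H](c1c(OCc2ccccc2)c(OCc2ccccc2)cc(OCc2ccccc2)c1)[C@H](OCOC)C(=O)OC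
F4 | step 11 | 4-(benzyloxy)-2-(methoxycarbonyl)-2-[(1R,2S)-3-methoxy-2-(methoxymethoxy)-3-oxo-1-(2,3,5-tris(benzyloxy)phenyl)propyl]-4-oxobutanoic acid | COC(=O)C(CC(=O)OCc1ccccc1)(C(=O)O)[C@@H](c1c(OCc2ccccc2)c(OCc2ccccc2)cc(OCc2ccccc2)c1)[C@H](OCOC)C(=O)OC
F5 | step 11 | 4-benzyl 1-methyl 2-[(1S,2S)-3-methoxy-2-(methoxymethoxy)-3-oxo-1-(2,3,5-tris(benzyloxy)phenyl)propyl]butanedioate | COC(=O)C(CC(=O)OCc1ccccc1)[C@@H](c1c(OCc2ccccc2)c(OCc2ccccc2)cc(OCc2ccccc2)c1)[C@H](OCOC)C(=O)OC
F6 | step 11 | 4-benzyl 1-methyl 2-[(1S,2S)-3-methoxy-2-(methoxymethoxy)-3-oxo-1-(2,3,5-tris(benzyloxy)phenyl)propyl]-3-(phenylselanyl)butanedioate | COC(=O)C(C([Se]c1ccccc1)C(=O)OCc1ccccc1)[C@@H](c1c(OCc2ccccc2)c(OCc2ccccc2)cc(OCc2ccccc2)c1)[C@H](OCOC)C(=O)OC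
F7 | step 12 | 4-benzyl 1-methyl (E)-2-[(1R,2S)-3-methoxy-2-(methoxymethoxy)-3-oxo-1-(3,5,6-tris(benzyloxy)-2-formylphenyl)propyl]but-2-enedioate | COC(=O)/C(=C/C(=O)OCc1ccccc1)[C@@H](c1c(OCc2ccccc2)c(OCc2ccccc2)cc(OCc2ccccc2)c1C=O)[C@H](OCOC)C(=O)OC
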